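**Assumption:** (S)-naringenin is available commercially at high ee (it is the natural citrus enantiomer, also obtained by hydrolysis of naringin). Its C2 stereocentre is the only stereocentre in the target and is never touched.

## Retrosynthetic overview
1. Target **1** (3′,6,8-triprenyl-(S)-naringenin) comes from the tri-allyl phenol **2** by a triple olefin cross-metathesis with 2-methyl-2-butene (allyl → prenyl).
2. **2** comes from the tri-O-allyl ether **3** by a triple aromatic Claisen [3,3] rearrangement. This is the key bond-forming step: 4′-O→C3′, 5-O→C6, 7-O→C8.
3. **3** comes from exhaustive O-allylation of (S)-naringenin **4**, which already contains the chromanone ring and the (2S) centre.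
4. No ring is formed in the route. The bicyclic core is bought, and the only new bonds are three aryl C–C bonds from the Claisen, then three alkene exchanges.

## Route

**Step 1**
Reactants: **4** (S)-naringenin; **5** allyl bromide
Product: **3** (2S)-5,7,4′-tri-O-allylnaringenin
Conditions: **5** (5 equiv), K2CO3 (5 equiv), KI (cat.), acetone, reflux
Reagents that add atoms: allyl bromide, C=CCBr
Why: Williamson etherification alkylates all three phenols, including the chelated 5-OH, under mild heterogeneous base. The C2 centre is not involved, and the short reaction time and moderate temperature limit retro-oxa-Michael racemisation.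

**Step 2**
Reactants: **3**
Product: **2** (2S)-3′,6,8-triallyl-5,7,4′-trihydroxyflavanone
Conditions: 1,2-dichlorobenzene, BHT (cat.), Ar, 190 °C (µW or sealed tube), 1–2 h
Reagents that add atoms: none
Why: The aromatic Claisen [3,3] rearrangement moves each allyl group from O to an ortho carbon, and the intermediate dienones tautomerise to phenols.
- The 4′-O-allyl group can only go to C3′.
- The 5-O-allyl group can only reach C6, because C4a is blocked.
- The 7-O-allyl group is then steered to C8, giving the 6,8-pattern.
- No stereocentre is made or changed, and the neutral, non-basic medium avoids ring-opening of the flavanone.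

**Step 3**
Reactants: **2**; **6** 2-methyl-2-butene
Product: **1** (2S)-3′,6,8-triprenyl-5,7,4′-trihydroxyflavanone (target)
Conditions: Hoveyda–Grubbs II (3 × 5 mol%, added portionwise), **6** (40 equiv), 1,4-benzoquinone (10 mol%), CH2Cl2, 40 °C, sealed tube, 24 h
Reagents that add atoms: 2-methyl-2-butene, CC=C(C)C (supplies the Me2C= terminus; propene is lost)
Why: Olefin cross-metathesis with a large excess of the trisubstituted alkene converts each terminal allyl arene into a prenyl arene. Benzoquinone suppresses Ru–H isomerisation to propenyl, free ortho-allyl phenols are tolerated, and C2 is untouched.

## Checks against the target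
- The target SMILES has a flavan-4-one core with OH at C5 and C7, prenyl at C6 and C8, and a 4′-OH/3′-prenyl B ring. Compound **1** has exactly this pattern.
- C2 is (S). The neighbour order (aryl, H, ring O, C3) and the CIP priorities O > aryl > CH2 are the same in **4**, **3**, **2** and **1**.
- Atom balance:

| Compound | Formula | Change |
|---|---|---|
| **4** | C15H12O5 | none |
| **3** | C24H24O5 | three H replaced by allyl (+C9H12) |
| **2** | C24H24O5 | isomer of **3** |
| **1** | C30H36O5 | +3 × C2H4 |

- Functional groups survive each step: the ketone and the benzylic ether tolerate all three sets of conditions, and the chelated 5-OH is free in the product.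

## Compound list
1 | (2S)-3′,6,8-triprenylnaringenin (target) | CC(C)=CCc1cc([C@@H]2CC(=O)c3c(O)c(CC=C(C)C)c(O)c(CC=C(C)C)c3O2)ccc1O | target
2 | (2S)-3′,6,8-triallyl-5,7,4′-trihydroxyflavanone | C=CCc1cc([C@@H]2CC(=O)c3c(O)c(CC=C)c(O)c(CC=C)c3O2)ccc1O | intermediate
3 | (2S)-5,7,4′-tri-O-allylnaringenin | C=CCOc1ccc([C@@H]2CC(=O)c3c(OCC=C)cc(OCC=C)cc3O2)cc1 | intermediate
4 | (S)-naringenin | Oc1ccc([C@@H]2CC(=O)c3c(O)cc(O)cc3O2)cc1 | starting material
5 | allyl bromide | C=CCBr | starting material
6 | 2-methyl-2-butene | CC=C(C)C | starting material

## Totals
Total steps: 3. Longest linear sequence: 3 steps.

## Three steps most likely to fail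
1. **Step 2 (triple Claisen).**
   - Risks: a mixture of regioisomers (6,6-diallyl dienone, para-Cope products), thermal racemisation, and decomposition at 190 °C.
   - Fallback: abandon the one-pot thermal triple rearrangement. Make only the 4′,7-di-O-allyl ether, run a low-temperature BCl3-mediated Claisen, then re-allylate the 7-OH and rearrange again to reach the remaining ring position. This is an iterative two-round sequence.
2. **Step 3 (triple cross-metathesis).**
   - Risks: incomplete conversion, allyl→propenyl isomerisation, and Ru chelation by the phenols.
   - Fallback: replace metathesis with a two-stage sequence. First, OsO4/NaIO4 cleavage of each allyl group to the arylacetaldehyde. Second, Wittig olefination with isopropylidene triphenylphosphorane to install the prenyl groups. This needs a racemisation check at C2 under the basic ylide conditions.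
3. **Step 1 (tri-allylation).**
   - Risks: slow alkylation of the chelated 5-OH, and partial racemisation through ring-opening to the chalcone under prolonged base.
   - Fallback: allylate only the 7-OH and 4′-OH under neutral Mitsunobu conditions (allyl alcohol, PPh3, DIAD). Handle the 5-OH by the iterative route above, where it stays free and directs C6 selectivity through the chelate-fixed Kekulé structure.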